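**Retrosynthetic overview**
1. Target 13 is cut at the enone C=C (Claisen–Schmidt, then MOM removal) into methyl ketone 9 and aldehyde 11. The enone is made last, so it never meets an oxidant.
2. The strategy rests on the dihydropyran ring O1–C2(Me)2–C3(OH)–C4H2 fused at C4a/C8a. O1 sits on the carbon next to the acyl-bearing C8, and OMe sits on C5. This ring is a prenyl group on C3 of paeonol, oxygenated at its alkene and tied back to the phenol oxygen.
3. 9 comes from prenyl arene 7. The C3–O bond is made by asymmetric epoxidation and the O1–C2 bond by 6-endo opening of that epoxide. This is the only ring formed in the route, since both benzene rings are bought.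
4. 7 comes from paeonol 1 by O-allylation, aromatic Claisen shift to the one open ortho carbon, cross metathesis with 2-methylbut-2-ene, and MOM protection.

Key step: step 5

Assumption: the L-fructose-derived enantiomer of the Shi ketone (1,2:4,5-di-O-isopropylidene-β-L-erythro-2,3-hexodiulo-2,6-pyranose) is taken as an available catalyst, since it is prepared from L-sorbose by an established sequence.

Step 1
Reactants: 1 paeonol (1-(2-hydroxy-4-methoxyphenyl)ethanone); 2 allyl bromide (3-bromoprop-1-ene)
Product: 3 1-[4-methoxy-2-(prop-2-en-1-yloxy)phenyl]ethanone
Conditions: K2CO3, DMF, 60 °C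
Reagents that add atoms: none
Why: Williamson ether synthesis, in which carbonate in a dipolar aprotic solvent breaks the hydrogen bond to the acetyl group and the phenoxide displaces bromide from an unhindered primary allylic carbon (SN2), an electrophile chosen because a chelated, flanked phenol alkylates poorly with tertiary halides.

Step 2
Reactants: 3 1-[4-methoxy-2-(prop-2-en-1-yloxy)phenyl]ethanone
Product: 4 1-[2-hydroxy-4-methoxy-3-(prop-2-en-1-yl)phenyl]ethanone (3-allylpaeonol)
Conditions: PhNEt2, 200 °C, Ar
Reagents that add atoms: none
Why: Aromatic Claisen rearrangement, in which one ortho carbon is blocked by the acetyl group, so the [3,3] shift that can end in tautomerisation goes to the C–H carbon between the two oxygens and restores the hydrogen-bonded phenol.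

Step 3
Reactants: 4 3-allylpaeonol; 5 2-methylbut-2-ene
Product: 6 1-[2-hydroxy-4-methoxy-3-(3-methylbut-2-en-1-yl)phenyl]ethanone (3-prenylpaeonol)
Conditions: Grubbs II (3 mol %), 2-methylbut-2-ene (excess), CH2Cl2, 35 °C (sealed)
Reagents that add atoms: none
Why: Olefin cross metathesis, in which the terminal alkene exchanges its CH2 end for the isopropylidene of 5, and the excess of the volatile partner and loss of propene drive the exchange to the trisubstituted alkene, which re-enters metathesis only slowly.

Step 4
Reactants: 6 3-prenylpaeonol
Product: 7 1-[4-methoxy-2-(methoxymethoxy)-3-(3-methylbut-2-en-1-yl)phenyl]ethanone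
Conditions: NaH, DMF, 0 °C; MOMCl, 0 °C to rt
Reagents that add atoms: chloromethyl methyl ether (MOMCl), COCCl
Why: MOM protection (O-alkylation by an α-chloro ether), in which irreversible deprotonation of the phenol, far more acidic than the methyl ketone, gives a phenoxide that takes up the small, very reactive electrophile despite two ortho neighbours, and the acetal withstands the pH 10.5 oxidation in which a free phenoxide would be oxidised or would open the epoxide 5-exo.

Step 5
Reactants: 7 1-[4-methoxy-2-(methoxymethoxy)-3-(3-methylbut-2-en-1-yl)phenyl]ethanone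
Product: 9 1-[(3S)-3-hydroxy-5-methoxy-2,2-dimethyl-3,4-dihydro-2H-chromen-8-yl]ethanone, via (S)-epoxide 8 (not isolated)
Conditions: (i) L-fructose-derived Shi ketone (0.3 equiv), Oxone, K2CO3, Bu4NHSO4 (cat.), MeCN–CH2(OMe)2, aq Na2B4O7/Na2EDTA buffer (pH 10.5), 0 °C; (ii) phase cut, solvent swap without purification, CSA (0.2 equiv), water-saturated CH2Cl2, 0 °C to rt
Reagents that add atoms: potassium peroxymonosulfate (active component of Oxone), [K+].[O-]S(=O)(=O)OO
Why: Stage (i) is a Shi asymmetric epoxidation: Oxone turns the chiral ketone into its dioxirane, which passes one oxygen to the nucleophilic trisubstituted C=C through a spiro transition state, while the deactivated aryl ketone, the arene and the acetal are left alone at 0 °C and pH 10.5. The D-fructose ketone converts RCH2CH=CMe2 alkenes into R epoxides, so the L-fructose-derived antipode is used, and this catalyst is the only element that fixes the S oxirane carbon that becomes C3. Stage (ii) follows the known acid-promoted closure of epoxidised ortho-prenylphenols to chroman-3-ols with one adjustment: a protonated trialkyl epoxide reacts much faster than a formaldehyde acetal hydrolyses, so the acid is applied after the phase cut in a non-nucleophilic solvent, where the acetal-bearing aryl oxygen (turned out of conjugation by its two ortho neighbours) is itself the nucleophile and the resulting oxonium ion expels MeOCH2+, which the dissolved water converts into formaldehyde and methanol. The pyran ring closes 6-endo-tet by O1–C2 bond formation at the tertiary oxirane carbon, where positive charge develops under acid, and base, which would steer a phenoxide to 5-exo attack at the secondary carbon, is never present once the oxygen is unmasked. The C3–O bond made in stage (i) is not broken, so C3 is carried through with retention as S. Selectivity between the two ether oxygens flanking the side chain is secured by the substrate, because only the MOM oxygen can lose a stabilised cation, whereas addition of the methoxy oxygen is reversible.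

Step 6
Reactants: 10 4-hydroxybenzaldehyde
Product: 11 4-(methoxymethoxy)benzaldehyde
Conditions: MOMCl, K2CO3, acetone, 0 °C to rt
Reagents that add atoms: chloromethyl methyl ether (MOMCl), COCCl
Why: MOM protection of an unhindered acidic phenol, which removes the phenoxide that would otherwise push electron density into the aldehyde and deactivate it in the base-mediated condensation.

Step 7
Reactants: 9 1-[(3S)-3-hydroxy-5-methoxy-2,2-dimethyl-3,4-dihydro-2H-chromen-8-yl]ethanone; 11 4-(methoxymethoxy)benzaldehyde
Product: 12 (2E)-1-[(3S)-3-hydroxy-5-methoxy-2,2-dimethyl-3,4-dihydro-2H-chromen-8-yl]-3-[4-(methoxymethoxy)phenyl]prop-2-en-1-one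
Conditions: KOH, EtOH–H2O, rt
Reagents that add atoms: none
Why: Claisen–Schmidt condensation (crossed aldol, E1cB dehydration), in which 9 is the only enolisable partner and 11 the only aldehyde, the conjugated E-enone is the thermodynamic product, no free ortho-phenol is present to close a flavanone, and C3 has no acidifying neighbour, so its configuration is not at risk.

Step 8
Reactants: 12 MOM-protected chalcone
Product: 13 (2E)-1-[(3S)-3-hydroxy-5-methoxy-2,2-dimethyl-3,4-dihydro-2H-chromen-8-yl]-3-(4-hydroxyphenyl)prop-2-en-1-one (target)
Conditions: 3 M aq HCl, MeOH, 50 °C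
Reagents that add atoms: none
Why: Acid-catalysed acetal cleavage (transacetalisation to methanol), which removes the aryl MOM ether under conditions that leave the enone, the aryl methyl ether, the tertiary alkyl aryl ether of the pyran ring and the secondary alcohol intact, so the E geometry and the 3S centre persist.

**Compound list**
1 | paeonol, 1-(2-hydroxy-4-methoxyphenyl)ethanone | COc1ccc(C(C)=O)c(O)c1 | starting material
2 | allyl bromide | C=CCBr | starting material
3 | 1-[4-methoxy-2-(prop-2-en-1-yloxy)phenyl]ethanone | COc1ccc(C(C)=O)c(OCC=C)c1 | intermediate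
4 | 1-[2-hydroxy-4-methoxy-3-(prop-2-en-1-yl)phenyl]ethanone | COc1ccc(C(C)=O)c(O)c1CC=C | intermediate
5 | 2-methylbut-2-ene | CC=C(C)C | starting material
6 | 1-[2-hydroxy-4-methoxy-3-(3-methylbut-2-en-1-yl)phenyl]ethanone | COc1ccc(C(C)=O)c(O)c1CC=C(C)C | intermediate
7 | 1-[4-methoxy-2-(methoxymethoxy)-3-(3-methylbut-2-en-1-yl)phenyl]ethanone | COCOc1c(C(C)=O)ccc(OC)c1CC=C(C)C | intermediate
8 | 1-[3-{[(2S)-3,3-dimethyloxiran-2-yl]methyl}-4-methoxy-2-(methoxymethoxy)phenyl]ethanone | COCOc1c(C(C)=O)ccc(OC)c1C[C@@H]2OC2(C)C | intermediate
9 | 1-[(3S)-3-hydroxy-5-methoxy-2,2-dimethyl-3,4-dihydro-2H-chromen-8-yl]ethanone | COc1ccc(C(C)=O)c2c1C[C@H](O)C(C)(C)O2 | intermediate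
10 | 4-hydroxybenzaldehyde | O=Cc1ccc(O)cc1 | starting material
11 | 4-(methoxymethoxy)benzaldehyde | COCOc1ccc(C=O)cc1 | intermediate
12 | (2E)-1-[(3S)-3-hydroxy-5-methoxy-2,2-dimethyl-3,4-dihydro-2H-chromen-8-yl]-3-[4-(methoxymethoxy)phenyl]prop-2-en-1-one | COc1ccc(C(=O)/C=C/c2ccc(OCOC)cc2)c2c1C[C@H](O)C(C)(C)O2 | intermediate
13 | (2E)-1-[(3S)-3-hydroxy-5-methoxy-2,2-dimethyl-3,4-dihydro-2H-chromen-8-yl]-3-(4-hydroxyphenyl)prop-2-en-1-one | COc1ccc(C(=O)/C=C/c2ccc(O)cc2)c2c1C[C@H](O)C(C)(C)O2 | target

Total step count: 8. Longest linear sequence: 7 (steps 1–5, 7, 8).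

**Steps most likely to fail**

Step 5.
- Facial selectivity may erode through the competing planar transition state, because the Z-methyl group of the prenyl unit crowds the catalyst.
- In the acid stage the activated epoxide may be diverted before the masked oxygen closes the ring, by hydride shift, capture by external water, or 5-exo closure.
- The fallback changes both the ring closure and the source of asymmetry. It sets out from 6.
- Oxidative cyclisation with DDQ (toluene, reflux) should give the chromene 1-(5-methoxy-2,2-dimethyl-2H-chromen-8-yl)ethanone F1.
- Jacobsen–Katsuki epoxidation follows ((S,S)-Mn(salen)Cl, buffered aq NaOCl, 4-phenylpyridine N-oxide, CH2Cl2, 0 °C). On 2,2-dimethylchromenes, a favoured substrate class for this catalyst, it should give the cis-fused epoxide 1-[(1aS,7bS)-7-methoxy-2,2-dimethyl-1a,7b-dihydro-2H-oxireno[2,3-c]chromen-4-yl]ethanone F2.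
- Hydrogenolysis of the benzylic C4–O bond (H2, 1 atm, Pd/C, EtOAc, monitored to spare the aryl ketone) leaves the C3–O bond in place. The fallback comes back to the route at 9.

Step 3.
- Ruthenium hydrides may move the allyl double bond into conjugation with the ring, or the exchange may stall at the disubstituted stage.
- The fallback brings in the five-carbon unit whole through the oxygen. It sets out from 1.
- Copper-catalysed O-alkylation with purchased 3-chloro-3-methylbut-1-yne (CuCl2 cat., DBU, MeCN, 0 °C) should give the tertiary propargyl ether 1-{4-methoxy-2-[(2-methylbut-3-yn-2-yl)oxy]phenyl}ethanone F3.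
- Lindlar semihydrogenation (H2, Pd/CaCO3–Pb, quinoline, EtOAc) should give 1-{4-methoxy-2-[(2-methylbut-3-en-2-yl)oxy]phenyl}ethanone F4.
- An aromatic Claisen rearrangement (PhNEt2, about 140 °C) with allyl inversion places the prenyl group on the same ortho carbon. The fallback comes back to the route at 6.

Step 7.
- Enolate addition may be slow and incomplete because the ortho-alkoxy group twists the acetyl group, and the aldehyde may be lost by Cannizzaro disproportionation during long exposure to strong base.
- The fallback switches from enolate to enol chemistry and drops the protecting group. It sets out from 9 and 10.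
- Anhydrous HCl in EtOH (0 °C to rt) condenses the enol of 9 with the protonated free hydroxy-aldehyde. No phenoxide is formed, so no protection is needed.
- The fallback comes back to the route directly at 13, so steps 6 and 8 fall away. It makes no compound outside the list (F0).

**Further compounds**
F1 | step 5 | 1-(5-methoxy-2,2-dimethyl-2H-chromen-8-yl)ethanone | COc1ccc(C(C)=O)c2c1C=CC(C)(C)O2
F2 | step 5 | 1-[(1aS,7bS)-7-methoxy-2,2-dimethyl-1a,7b-dihydro-2H-oxireno[2,3-c]chromen-4-yl]ethanone | COc1ccc(C(C)=O)c2c1[C@@H]3O[C@@H]3C(C)(C)O2
F3 | step 3 | 1-{4-methoxy-2-[(2-methylbut-3-yn-2-yl)oxy]phenyl}ethanone | COc1ccc(C(C)=O)c(OC(C)(C)C#C)c1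
F4 | step 3 | 1-{4-methoxy-2-[(2-methylbut-3-en-2-yl)oxy]phenyl}ethanone | COc1ccc(C(C)=O)c(OC(C)(C)C=C)c1
F0 | step 7 | none | none
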